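Ring B (C1, C5–C10; guaiane numbering, ring A = C1–C5) is closed by a thermal Cope/carbonyl-ene cascade. The precursor looks unlike the target: C6, C7 and C11 sit as a 1,1-dimethylallyl group on C3, beside a C4=C5 alkene, while C1 carries a Z-alkylidene arm ending in the C8 aldehyde. The [3,3] shift moves this unit suprafacially to C5 (C5–C6 bond; C5 configuration relayed from C3) and leaves C3=C4 for a later hydrogenation that sets C4. The prenyl group thus formed is trapped by the aldehyde (C7–C8 bond, C7/C8 trans). The cascade exploits the allylic C3–C4–C5 array of ring A and the C8-hydroxy/C7-isopropenyl homoallylic pattern of ring B.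

Key step: step 9

Remark: the R-configured oxazaborolidine in step 4 is specified on the assumption that the Z-alkylidene flank of ketone 6 (its CH2 points at the carbonyl) acts as the large group; if the sense proves opposite, the S catalyst is used.

Step 1
Reactants: 1 2-methylcyclopent-2-en-1-one; 2 N-methoxy-N-methylacetamide
Product: 3 5-acetyl-2-methylcyclopent-2-en-1-one (racemic, enolised 1,3-diketone)
Conditions: LiN(iPr)2, THF, −78 °C; then 2, −78 to 0 °C; aq HCl
Reagents that add atoms: none
Why: Kinetic deprotonation gives the cross-conjugated alpha-prime lithium enolate (future C1), which is C-acylated by the Weinreb amide through a tetrahedral chelate that collapses only on work-up (enolate acylation), and no lasting stereocenter is formed.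

Step 2
Reactants: 3 5-acetyl-2-methylcyclopent-2-en-1-one
Product: 4 (Z)-1-(3-methyl-2-oxocyclopent-3-en-1-ylidene)ethyl trifluoromethanesulfonate (triflate oxygen cis to the ring carbonyl)
Conditions: NaH, THF, 0 °C; Tf2O, −78 to 0 °C
Reagents that add atoms: trifluoromethanesulfonic anhydride, O=S(=O)(OS(=O)(=O)C(F)(F)F)C(F)(F)F
Why: The U-shaped sodium chelate of the 1,3-diketone holds both oxygens syn, and sulfonylation at the less hindered exocyclic oxygen, which keeps the ring enone intact, should give the Z enol triflate (enol triflate formation from a chelated 1,3-dicarbonyl enolate).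

Step 3
Reactants: 4 (Z)-1-(3-methyl-2-oxocyclopent-3-en-1-ylidene)ethyl trifluoromethanesulfonate; 5 (1,3-dioxolan-2-ylmethyl)zinc bromide
Product: 6 (5Z)-5-[1-(1,3-dioxolan-2-yl)propan-2-ylidene]-2-methylcyclopent-2-en-1-one
Conditions: PdCl2(dppf) (5 mol%), THF, 50 °C
Reagents that add atoms: none
Why: Negishi coupling of an alkenyl triflate proceeds with retention of alkene geometry, so the acetal arm (C9–C8) takes the place of the triflate cis to the ring carbonyl C5 and fixes the C1=C10 geometry needed for ring B closure.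

Step 4
Reactants: 6 (5Z)-5-[1-(1,3-dioxolan-2-yl)propan-2-ylidene]-2-methylcyclopent-2-en-1-one
Product: 7 (1S,5Z)-5-[1-(1,3-dioxolan-2-yl)propan-2-ylidene]-2-methylcyclopent-2-en-1-ol
Conditions: (R)-2-methyl-CBS-oxazaborolidine (20 mol%), catecholborane, PhMe, −78 °C; aqueous work-up
Reagents that add atoms: none
Why: Corey–Bakshi–Shibata reduction should reduce the cross-conjugated dienone in the 1,2-sense with hydride delivered to one carbonyl face under catalyst control, which sets the C5 carbinol as S, the source of all later stereocenters.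

Step 5
Reactants: 7 (1S,5Z)-5-[1-(1,3-dioxolan-2-yl)propan-2-ylidene]-2-methylcyclopent-2-en-1-ol; 8 3-bromo-2-methylprop-1-ene
Product: 9 2-{(2Z)-2-[(2S)-3-methyl-2-(2-methylprop-2-en-1-yloxy)cyclopent-3-en-1-ylidene]propyl}-1,3-dioxolane
Conditions: NaH, Bu4NI (cat.), THF/DMF, 0 °C to rt
Reagents that add atoms: none
Why: Williamson etherification of the sodium alkoxide with the primary allylic bromide occurs at oxygen and leaves the C5 stereocenter untouched.

Step 6
Reactants: 9 2-{(2Z)-2-[(2S)-3-methyl-2-(2-methylprop-2-en-1-yloxy)cyclopent-3-en-1-ylidene]propyl}-1,3-dioxolane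
Product: 11 2-{(1S,4Z)-4-[1-(1,3-dioxolan-2-yl)propan-2-ylidene]-2-methylcyclopent-2-en-1-yl}-2-methylpropanal, via isobutenyl ether 10 (not isolated)
Conditions: [Ir(PCy3)3]BPh4 (2 mol%), CH2Cl2/acetone, rt; then PPh3 (6 mol%), ClCH2CH2Cl, 80 °C
Reagents that add atoms: none
Why: The iridium hydride isomerises only the unhindered methallyl alkene to the 2-methylprop-1-enyl ether, and the resulting allyl vinyl ether undergoes a suprafacial Claisen rearrangement toward C3 (the C10 terminus would require two adjacent quaternary carbons), so C11 is delivered to the ring face that carried the C5–O bond, C3 is set as S and C4=C5 is created (olefin isomerisation–Claisen rearrangement).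

Step 7
Reactants: 11 2-{(1S,4Z)-4-[1-(1,3-dioxolan-2-yl)propan-2-ylidene]-2-methylcyclopent-2-en-1-yl}-2-methylpropanal
Product: 12 2-{(2Z)-2-[(4S)-3-methyl-4-(2-methylbut-3-en-2-yl)cyclopent-2-en-1-ylidene]propyl}-1,3-dioxolane
Conditions: Ph3PCH3Br, KOtBu, THF, 0 °C to rt
Reagents that add atoms: methyltriphenylphosphonium bromide, C[P+](c1ccccc1)(c1ccccc1)c1ccccc1.[Br-]
Why: Wittig methylenation of the non-enolisable neopentyl aldehyde gives the 1,1-dimethylallyl group (C6=C7 on C11) and cannot epimerise C3.

Step 8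
Reactants: 12 2-{(2Z)-2-[(4S)-3-methyl-4-(2-methylbut-3-en-2-yl)cyclopent-2-en-1-ylidene]propyl}-1,3-dioxolane
Product: 13 (3Z)-3-[(4S)-3-methyl-4-(2-methylbut-3-en-2-yl)cyclopent-2-en-1-ylidene]butanal
Conditions: LiBF4, MeCN/H2O (98:2), rt
Reagents that add atoms: water, O
Why: Mild Lewis-acid hydrolysis of the dioxolane unmasks the C8 aldehyde without acid strong enough to shift the diene or to conjugate the beta,gamma-unsaturated aldehyde (acetal hydrolysis).

Step 9
Reactants: 13 (3Z)-3-[(4S)-3-methyl-4-(2-methylbut-3-en-2-yl)cyclopent-2-en-1-ylidene]butanal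
Product: 15 (3aS,5R,6S)-3,8-dimethyl-5-(prop-1-en-2-yl)-1,3a,4,5,6,7-hexahydroazulen-6-ol, via prenyl aldehyde 14 (not isolated)
Conditions: PhMe (0.01 M), BHT (cat.), sealed tube, 180–200 °C
Reagents that add atoms: none
Why: On heating, 13 undergoes a Cope rearrangement of the 1,5-diene C6=C7–C11–C3–C4=C5 through a six-membered transition state bridged across ring A, which breaks C3–C11, forms C5–C6 and moves the ring alkene to C3=C4 to give prenyl aldehyde 14. The closest known reaction type is the thermal sigmatropic shift/carbonyl-ene cascade (oxy-Cope/ene sequences and the cyclisation of citronellal-type aldehydes). Ring B is then closed by an intramolecular carbonyl-ene reaction in which the C8 aldehyde adds to the proximal alkene carbon C7 (7-membered closure, exo to the C7=C11 alkene) while a C12 hydrogen passes to oxygen, forming C7–C8 and the isopropenyl group. C5 is controlled by the C3 stereocenter, because the tether can reach only the ring A face on which C11 was attached (suprafacial 1,3-chirality transfer), and C7 and C8 are controlled by a chair-like ene transition state with the forming isopropenyl group, the C8–O bond and the ring A bond at C5 all pseudo-equatorial, which should give C7/C8 trans and H5/H7 cis. The step needs the Cope shift to precede any ene reaction of 13 and the 7-membered to beat the 8-membered closure; the first is secured by the s-trans-locked diene, whose internal carbon C5 is a poor ene terminus, and the second by the Z geometry of C1=C10, which holds C8 next to C7, and by the polarisation of the trisubstituted alkene toward tertiary C11. The near-thermoneutral Cope equilibrium is drained by the irreversible ene step, so both bonds are made in one operation.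

Step 10
Reactants: 15 (3aS,5R,6S)-3,8-dimethyl-5-(prop-1-en-2-yl)-1,3a,4,5,6,7-hexahydroazulen-6-ol
Product: 16 (3aS,5S,6S)-5-(2-hydroxypropan-2-yl)-3,8-dimethyl-1,3a,4,5,6,7-hexahydroazulen-6-ol
Conditions: Hg(OAc)2 (1.05 equiv), THF/H2O, rt; then NaBH4, aq NaOH, 0 °C
Reagents that add atoms: water, O
Why: Oxymercuration–demercuration places the hydroxyl on the more substituted carbon and is much faster for the 1,1-disubstituted isopropenyl alkene than for the trisubstituted C3=C4 and tetrasubstituted C1=C10 alkenes, so one equivalent should install the C11 tertiary alcohol without touching a stereocenter.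

Step 11
Reactants: 16 (3aS,5S,6S)-5-(2-hydroxypropan-2-yl)-3,8-dimethyl-1,3a,4,5,6,7-hexahydroazulen-6-ol
Product: 17 (3S,3aS,5S,6S)-5-(2-hydroxypropan-2-yl)-3,8-dimethyl-1,2,3,3a,4,5,6,7-octahydroazulen-6-ol
Conditions: H2 (1 atm), PtO2 (5 mol%), EtOAc, rt
Reagents that add atoms: none
Why: Heterogeneous syn-hydrogenation should reduce the trisubstituted ring A alkene from its open face, the one bearing H5 and opposite to C6 and ring B, which places H4 cis to H5 (C4 methyl cis to C6, 3S), while the tetrasubstituted C1=C10 alkene stays inert.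

Step 12
Reactants: 17 (3S,3aS,5S,6S)-5-(2-hydroxypropan-2-yl)-3,8-dimethyl-1,2,3,3a,4,5,6,7-octahydroazulen-6-ol; 18 (E)-3-(4-acetoxyphenyl)prop-2-enoic acid
Product: 19 (3S,3aS,5S,6S)-5-(2-hydroxypropan-2-yl)-3,8-dimethyl-1,2,3,3a,4,5,6,7-octahydroazulen-6-yl (E)-3-(4-acetoxyphenyl)prop-2-enoate
Conditions: DCC, DMAP (cat.), CH2Cl2, 0 °C to rt
Reagents that add atoms: none
Why: Steglich esterification acylates the secondary C8 hydroxyl because the tertiary C11 hydroxyl is too hindered, and C8 keeps its configuration since the C8–O bond is not broken.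

Step 13
Reactants: 19 (3S,3aS,5S,6S)-5-(2-hydroxypropan-2-yl)-3,8-dimethyl-1,2,3,3a,4,5,6,7-octahydroazulen-6-yl (E)-3-(4-acetoxyphenyl)prop-2-enoate
Product: 20 (3S,3aS,5S,6S)-5-(2-hydroxypropan-2-yl)-3,8-dimethyl-1,2,3,3a,4,5,6,7-octahydroazulen-6-yl (E)-3-(4-hydroxyphenyl)prop-2-enoate (CNP0403230.1)
Conditions: K2CO3 (0.2 equiv), MeOH, 0 °C
Reagents that add atoms: none
Why: Base-catalysed methanolysis cleaves the activated aryl acetate far faster than the hindered secondary cinnamate and releases the phenol of the target (transesterification).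

Compound list
1 | 2-methylcyclopent-2-en-1-one | CC1=CCCC1=O | starting material
2 | N-methoxy-N-methylacetamide | CC(=O)N(C)OC | starting material
3 | 5-acetyl-2-methylcyclopent-2-en-1-one (racemic, enolised) | CC(=O)C1CC=C(C)C1=O | intermediate
4 | (Z)-1-(3-methyl-2-oxocyclopent-3-en-1-ylidene)ethyl trifluoromethanesulfonate | O=C1C(C)=CC/C1=C(\C)OS(=O)(=O)C(F)(F)F | intermediate
5 | (1,3-dioxolan-2-ylmethyl)zinc bromide | Br[Zn]CC1OCCO1 | starting material
6 | (5Z)-5-[1-(1,3-dioxolan-2-yl)propan-2-ylidene]-2-methylcyclopent-2-en-1-one | O=C1C(C)=CC/C1=C(\C)CC2OCCO2 | intermediate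
7 | (1S,5Z)-5-[1-(1,3-dioxolan-2-yl)propan-2-ylidene]-2-methylcyclopent-2-en-1-ol | O[C@H]1C(C)=CC/C1=C(\C)CC2OCCO2 | intermediate
8 | 3-bromo-2-methylprop-1-ene | C=C(C)CBr | starting material
9 | 2-{(2Z)-2-[(2S)-3-methyl-2-(2-methylprop-2-en-1-yloxy)cyclopent-3-en-1-ylidene]propyl}-1,3-dioxolane | C=C(C)CO[C@H]1C(C)=CC/C1=C(\C)CC2OCCO2 | intermediate
10 | 2-{(2Z)-2-[(2S)-3-methyl-2-(2-methylprop-1-en-1-yloxy)cyclopent-3-en-1-ylidene]propyl}-1,3-dioxolane (isobutenyl ether) | CC(C)=CO[C@H]1C(C)=CC/C1=C(\C)CC2OCCO2 | intermediate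
11 | 2-{(1S,4Z)-4-[1-(1,3-dioxolan-2-yl)propan-2-ylidene]-2-methylcyclopent-2-en-1-yl}-2-methylpropanal | O=CC(C)(C)[C@H]1C/C(=C(\C)CC2OCCO2)C=C1C | intermediate
12 | 2-{(2Z)-2-[(4S)-3-methyl-4-(2-methylbut-3-en-2-yl)cyclopent-2-en-1-ylidene]propyl}-1,3-dioxolane | C=CC(C)(C)[C@H]1C/C(=C(\C)CC2OCCO2)C=C1C | intermediate
13 | (3Z)-3-[(4S)-3-methyl-4-(2-methylbut-3-en-2-yl)cyclopent-2-en-1-ylidene]butanal | C=CC(C)(C)[C@H]1C/C(=C(\C)CC=O)C=C1C | intermediate
14 | (3Z)-3-[(2S)-3-methyl-2-(3-methylbut-2-en-1-yl)cyclopent-3-en-1-ylidene]butanal (prenyl aldehyde) | CC(C)=CC[C@H]1C(C)=CC/C1=C(\C)CC=O | intermediate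
15 | (3aS,5R,6S)-3,8-dimethyl-5-(prop-1-en-2-yl)-1,3a,4,5,6,7-hexahydroazulen-6-ol | CC1=C2CC=C(C)[C@@H]2C[C@H](C(C)=C)[C@@H](O)C1 | intermediate
16 | (3aS,5S,6S)-5-(2-hydroxypropan-2-yl)-3,8-dimethyl-1,3a,4,5,6,7-hexahydroazulen-6-ol | CC1=C2CC=C(C)[C@@H]2C[C@H](C(C)(C)O)[C@@H](O)C1 | intermediate
17 | (3S,3aS,5S,6S)-5-(2-hydroxypropan-2-yl)-3,8-dimethyl-1,2,3,3a,4,5,6,7-octahydroazulen-6-ol | CC1=C2CC[C@H](C)[C@@H]2C[C@H](C(C)(C)O)[C@@H](O)C1 | intermediate
18 | (E)-3-(4-acetoxyphenyl)prop-2-enoic acid | CC(=O)Oc1ccc(/C=C/C(=O)O)cc1 | starting material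
19 | (3S,3aS,5S,6S)-5-(2-hydroxypropan-2-yl)-3,8-dimethyl-1,2,3,3a,4,5,6,7-octahydroazulen-6-yl (E)-3-(4-acetoxyphenyl)prop-2-enoate | CC1=C2CC[C@H](C)[C@@H]2C[C@H](C(C)(C)O)[C@@H](OC(=O)/C=C/c2ccc(OC(C)=O)cc2)C1 | intermediate
20 | (3S,3aS,5S,6S)-5-(2-hydroxypropan-2-yl)-3,8-dimethyl-1,2,3,3a,4,5,6,7-octahydroazulen-6-yl (E)-3-(4-hydroxyphenyl)prop-2-enoate | CC1=C2CC[C@H](C)[C@@H]2C[C@H](C(C)(C)O)[C@@H](OC(=O)/C=C/c2ccc(O)cc2)C1 | target

Total step count: 13. Longest linear sequence: 13 steps (1 to 20).

Steps most likely to fail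

Step 9. The aldehyde may add in an ene or Prins sense to the diene of 13 before the sigmatropic shift, or the uncatalysed ene closure may show poor facial control at C7 and C8. The fallback sets out from 12 and returns at 15, making the two bonds in separate operations. Acetal 12 is heated alone (PhMe, 180 °C), where only the Cope shift can occur, to give 2-{(2Z)-2-[(2S)-3-methyl-2-(3-methylbut-2-en-1-yl)cyclopent-3-en-1-ylidene]propyl}-1,3-dioxolane F1, with unrearranged 12 recycled. F1 is hydrolysed (LiBF4, wet MeCN) to 14, now isolated, and ring B is closed at −78 °C with Me2AlCl in CH2Cl2, a Lewis-acid carbonyl-ene cyclisation whose tighter transition state should favour the trans, all-equatorial product 15.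

Step 4. Enantiofacial discrimination may be poor because both flanks of the carbonyl of 6 are hindered sp2 carbons, and the sense of induction is uncertain. The fallback sets out from 6 and returns at 7. Luche reduction (NaBH4, CeCl3·7H2O, MeOH, −78 °C) gives racemic (5Z)-5-[1-(1,3-dioxolan-2-yl)propan-2-ylidene]-2-methylcyclopent-2-en-1-ol F2. Kinetic resolution with Candida antarctica lipase B and vinyl acetate in MTBE should acetylate the R enantiomer to (1R,5Z)-5-[1-(1,3-dioxolan-2-yl)propan-2-ylidene]-2-methylcyclopent-2-en-1-yl acetate F3 and leave the S alcohol 7, which is separated by chromatography.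

Step 2. Sulfonylation may occur at the ring oxygen, or the chelate may open and the Z geometry be lost. The fallback sets out from 1 and returns at 6, replacing steps 1 to 3 by an aldol condensation. The LiN(iPr)2 enolate of 1 is added to 1-(1,3-dioxolan-2-yl)propan-2-one to give 5-[1-(1,3-dioxolan-2-yl)-2-hydroxypropan-2-yl]-2-methylcyclopent-2-en-1-one F4. F4 is converted with MsCl and Et3N into its methanesulfonate F5 (not isolated), and DBU-induced elimination gives 6 together with its geometric isomer (5E)-5-[1-(1,3-dioxolan-2-yl)propan-2-ylidene]-2-methylcyclopent-2-en-1-one F6. The isomers are separated by chromatography, and F6 is re-equilibrated by reversible conjugate addition of catalytic PBu3 and recycled.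

Further compounds
F1 | step 9 | 2-{(2Z)-2-[(2S)-3-methyl-2-(3-methylbut-2-en-1-yl)cyclopent-3-en-1-ylidene]propyl}-1,3-dioxolane | CC(C)=CC[C@H]1C(C)=CC/C1=C(\C)CC2OCCO2
F2 | step 4 | (5Z)-5-[1-(1,3-dioxolan-2-yl)propan-2-ylidene]-2-methylcyclopent-2-en-1-ol (racemic) | OC1C(C)=CC/C1=C(\C)CC2OCCO2
F3 | step 4 | (1R,5Z)-5-[1-(1,3-dioxolan-2-yl)propan-2-ylidene]-2-methylcyclopent-2-en-1-yl acetate | CC(=O)O[C@@H]1C(C)=CC/C1=C(\C)CC2OCCO2
F4 | step 2 | 5-[1-(1,3-dioxolan-2-yl)-2-hydroxypropan-2-yl]-2-methylcyclopent-2-en-1-one (diastereomer mixture) | CC1=CCC(C(C)(O)CC2OCCO2)C1=O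
F5 | step 2 | 1-(1,3-dioxolan-2-yl)-2-(3-methyl-2-oxocyclopent-3-en-1-yl)propan-2-yl methanesulfonate | CC1=CCC(C(C)(OS(C)(=O)=O)CC2OCCO2)C1=O
F6 | step 2 | (5E)-5-[1-(1,3-dioxolan-2-yl)propan-2-ylidene]-2-methylcyclopent-2-en-1-one | O=C1C(C)=CC/C1=C(/C)CC2OCCO2
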